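All runs come from a simulation with constants of no real substance, noise included.

I charge 0.0050 M of solid electrophile with 4.75 mM of nucleophile, none of the solid being in solution at the start. Eta and gamma differ from the earlier runs, and from each other, in their scavenger.

all flasks: solid electrophile 0.0050 M; nucleophile 4.75 mM

| charge | scavenger | remark | time |
|---|---|---|---|
| red | 1.3 mM | run made earlier |  |
| teal | 1.8 mM | run made earlier |  |
| eta | 1.50 mM |  | 2.5 min |
| gamma | 2.20 mM |  | 2.5 min |

- red (time / min: solid electrophile / %, target / %): 0.167: 98, 5; 0.417: 92, 11; 0.667: 85, 13; 1.00: 80, 22; 1.50: 67, 32; 2.00: 52, 41; 2.50: 48, 45
- teal (time / min: solid electrophile / %, target / %): 0.333: 94, 8; 0.667: 88, 13; 1.00: 79, 19; 1.33: 73, 24; 2.00: 59, 40; 2.50: 49, 50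

(readings scatter by 2 percentage points)

- the analysis behind the earlier runs scatters by 2 percentage points, standard deviation
- at the start none of the solid electrophile is in solution
- what has only dissolved of solid electrophile counts as not reacted

* part of the solid electrophile that has reacted (what has only dissolved counts as not reacted) at the end, eta
* part of the solid electrophile that has reacted (what has only dissolved counts as not reacted) at the end, gamma
* what raising the concentration of scavenger from its lowest to its highest value here does to the part of the solid electrophile that has reacted (what has only dissolved counts as not reacted) (changes below 5 percentage points count as none) (it rises / it falls / no change)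

How fast does the solid go? By 2.50 min, red has lost 52.0%, and by 2.50 min, teal has lost 51.0%. Red already shows 20.0% lost at 1.00 min, so the loss runs nearly straight, like a zero-order step. I carry one number, r = 0.206 /min, the slope: the fraction of the charge lost per minute, averaged over both runs. Over 2.5 min, r gives 51.5% lost from the solid, and I take that as my first answer for the part reacted in eta and in gamma, setting aside what has only dissolved; target at that time reads 45% in red and 50% in teal.

Can the nucleophile pay for that? I put the first answer back in and suppose that each reacted electrophile takes one nucleophile while its acid ties up a second. The demand is then 5.15 mM, more than the 4.75 mM charged. On this supposition eta draws on its scavenger, but nucleophile and scavenger together cover the demand, so my first answer stands.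

Does the scavenger shift it? Red and teal differ by 1 percentage point, less than the 5 points that counts as a change, so I expect no change.

The forecast gives 51% for eta, 51% for gamma and no change, just below my figure, holding that “scavenger has no visible effect on the rate”.

The flask gives 49.2% for eta, 49.7% for gamma and no change, the change being 0.49 points.

    nucleophile + acid set free ⇌ protonated nucleophile, settled at all times (K = 52000 /M)
    acid set free + scavenger → scavenged by-product (k = 195 /M/s)
    solid electrophile ⇌ electrophile, rate k3*(cs3 - [electrophile]) while solid is left; crystals form when [electrophile] > cs3 (solubility = 3.40 mM, k = 0.00528 /s)
    nucleophile + acid set free ⇌ idle adduct, settled at all times (K = 9100 /M)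
    electrophile + nucleophile → acid set free + target (k = 159 /M/s)
    electrophile + target → side product (k = 0.430 /M/s)

For eta, r over 2.5 min stands 2.3 points above the 49.2% found, with 3.61% of the charge dissolved as electrophile. Now take eta read at 1.0 min: r gives 20.6%, and this neighbour shows 20.6% reacted, with 20.5% target. At that reading, 58% of its nucleophile and 97% of its scavenger are still unbound. At 2.50 min, eta keeps 63% of its scavenger and 9.6% of its nucleophile.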